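**Plan**

- Retrosynthesis: the C6–C6' biaryl bond is cut first (Suzuki coupling of a 6-bromide and a 6-boronate that differ only at C4). In the monomer, the bonds O1–C8a and C4a–C4 are then cut together.
- Enabling feature: on ring A, C8a (bearing O1, next to the C8 oxygen) is ortho to C4a (bearing C4), and C4 is a carbinol that can be carried as a ketone. A C4 ketone on C4a activates a fluorine on C8a, so ring C is closed as a chroman-4-one from a 2-fluoroaryllithium and a cyclic acetonide ester of the aldol acid, which releases the O1 alkoxide only after the C4a–C4 bond exists.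
- Regiochemistry is locked by bromine at C4a and fluorine at C8a. An aryne across C4a/C8a is not used because an oxygen nucleophile would add at C4a, meta to the C8 oxygen.
- Forward order: syn glycolate aldol (C2–C3) → acid → 1,3-dioxan-4-one; 3-fluorocatechol → dibenzyl ether → bromide; annulation (ring C) → ketone reduction → C6 bromination → C4 epimerisation of one portion → borylation → Suzuki coupling → hydrogenolysis.
- Stereochemistry: C2 and C3 of both halves come from the oxazolidinone-controlled syn aldol. C4 (R) comes from hydride addition anti to the 3-benzyloxy group. C4' (S) comes from SN1 exchange with water entering anti to the 3-benzyloxy group.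

Key step: step 7

Assumption: the target has no descriptor for the C6–C6' axis; with one ortho oxygen on each ring the biaryl is taken to rotate freely, so no axial control is planned. Flavan numbering (O1, C2, C3, C4, C4a, C5–C8, C8a) is used throughout.

**Route**

Step 1
Reactants: 1 (S)-4-benzyl-1,3-oxazolidin-2-one; 2 (benzyloxy)acetyl chloride
Product: 3 (4S)-4-benzyl-3-[(benzyloxy)acetyl]-1,3-oxazolidin-2-one
Conditions: Et3N, DMAP (cat.), CH2Cl2, 0 °C to rt
Reagents that add atoms: none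
Why: N-acylation of the oxazolidinone by the acid chloride (DMAP-catalysed acyl transfer) is routine for this auxiliary and creates no stereocenter.

Step 2
Reactants: 3 (4S)-4-benzyl-3-[(benzyloxy)acetyl]-1,3-oxazolidin-2-one; 4 4-(benzyloxy)benzaldehyde
Product: 6 (4S)-4-benzyl-3-[(2S,3R)-2-(benzyloxy)-3-[4-(benzyloxy)phenyl]-3-hydroxypropanoyl]-1,3-oxazolidin-2-one, via dibutylboron Z-enolate 5 (not isolated)
Conditions: Bu2BOTf, Et3N, CH2Cl2, −78 to 0 °C; then 4, −78 to 0 °C; work-up MeOH, pH 7 buffer, 30% H2O2, 0 °C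
Reagents that add atoms: none
Why: Evans syn aldol reaction, in which the boron Z-enolate reacts through a chair Zimmerman–Traxler transition state on the face away from the auxiliary benzyl group, so both new centers (2S,3R, the later C3 and C2) should form as the syn adduct with the future O1 free and the future O3 already benzylated.

Step 3
Reactants: 6 (4S)-4-benzyl-3-[(2S,3R)-2-(benzyloxy)-3-[4-(benzyloxy)phenyl]-3-hydroxypropanoyl]-1,3-oxazolidin-2-one
Product: 8 (2S,3R)-2-(benzyloxy)-3-[4-(benzyloxy)phenyl]-3-hydroxypropanoic acid, via peroxy acid 7 (not isolated)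
Conditions: LiOH, 30% H2O2, THF–H2O, 0 °C; then aq Na2SO3; then 1 M HCl to pH 3, 0 °C
Reagents that add atoms: hydrogen peroxide, OO
Why: Hydroperoxide-mediated cleavage of the N-acyl oxazolidinone (attack at the exocyclic carbonyl, then sulfite reduction of the peroxy acid) is the standard hydrolysis of such aldol adducts and breaks no bond at either stereocenter.

Step 4
Reactants: 8 (2S,3R)-2-(benzyloxy)-3-[4-(benzyloxy)phenyl]-3-hydroxypropanoic acid
Product: 9 (5S,6R)-5-(benzyloxy)-6-[4-(benzyloxy)phenyl]-2,2-dimethyl-1,3-dioxan-4-one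
Conditions: 2-methoxypropene, PPTS (cat.), 4 Å molecular sieves, CH2Cl2, 0 °C
Reagents that add atoms: 2-methoxypropene, COC(C)=C
Why: Acid-catalysed ketalisation with an enol ether ties the hydroxyl and carboxyl groups of the β-hydroxy acid into a 1,3-dioxan-4-one (a known class of such acids) without touching either stereocenter, and a ketone-derived acetal is chosen so that no acetal hydrogen is available for a later hydride shift.

Step 5
Reactants: 10 3-fluorobenzene-1,2-diol
Product: 11 1,2-bis(benzyloxy)-3-fluorobenzene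
Conditions: BnBr, K2CO3, DMF, 60 °C
Reagents that add atoms: benzyl bromide, BrCc1ccccc1
Why: Williamson ether synthesis on both phenols.

Step 6
Reactants: 11 1,2-bis(benzyloxy)-3-fluorobenzene
Product: 12 1,2-bis(benzyloxy)-4-bromo-3-fluorobenzene
Conditions: NBS, MeCN, 0 °C to rt, dark
Reagents that add atoms: N-bromosuccinimide, O=C1CCC(=O)N1Br
Why: Electrophilic aromatic bromination should go para to the less hindered 1-benzyloxy group (the position next to fluorine), as 3-fluoroanisole brominates para to its alkoxy group, while the flanked 2-benzyloxy group is twisted out of plane and activates its own para position little.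

Step 7
Reactants: 12 1,2-bis(benzyloxy)-4-bromo-3-fluorobenzene; 9 (5S,6R)-5-(benzyloxy)-6-[4-(benzyloxy)phenyl]-2,2-dimethyl-1,3-dioxan-4-one
Product: 16 (2R,3S)-3,7,8-tris(benzyloxy)-2-[4-(benzyloxy)phenyl]-2,3-dihydro-4H-chromen-4-one, via aryllithium 13 (not isolated), via cyclic lithium hemiketal 14 (not isolated), via lithium keto-alkoxide 15 (not isolated)
Conditions: 12, n-BuLi (1.0 equiv), THF, −78 °C, 20 min; add to 9 (1.05 equiv) in THF, −78 °C, 1 h; warm to rt; aq NH4Cl
Reagents that add atoms: none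
Why: Bromine–lithium exchange gives the 2-fluoroaryllithium 13, whose carbanion carbon (the future C4a) adds to the lactone-type carbonyl of 9 to form the C4a–C4 bond as the cyclic lithium hemiketal 14, which should persist at −78 °C so that no ketone meets 13; on warming 14 opens, loses acetone and unveils the alkoxide 15, whose oxygen (the future O1) attacks C8a, the fluorine-bearing carbon ortho to the new ketone, by addition–elimination (SNAr) with loss of LiF. The closest known reaction types are the acylation of organolithium reagents by lactones and dioxanones to give hydroxy ketones and the closure of chroman-4-ones by intramolecular SNAr of 2-fluoroaryl β-hydroxy ketones. Ring C closes by 6-exo-trig addition of O1 to C8a through a Meisenheimer intermediate. No stereocenter is created: the bonds at C2 and C3 come unchanged from 9, so the syn aldol relation becomes the 2,3-cis (2R,3S) ketone. The step needs regioselectivity (oxygen at C8a, carbon at C4a), fixed by the positions of bromine and fluorine in 12, and it needs mono-addition and configurational integrity at C3, which rest on the hemiketal holding the ketone back and on the only base in the flask being the alkoxide that is consumed in the ring closure.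

Step 8
Reactants: 16 (2R,3S)-3,7,8-tris(benzyloxy)-2-[4-(benzyloxy)phenyl]-2,3-dihydro-4H-chromen-4-one
Product: 17 (2R,3R,4R)-3,7,8-tris(benzyloxy)-2-[4-(benzyloxy)phenyl]-3,4-dihydro-2H-chromen-4-ol
Conditions: NaBH4, THF–MeOH, −20 to 0 °C
Reagents that add atoms: none
Why: Hydride reduction of the aryl ketone, in which hydride should enter C4 axially and anti to the pseudo-axial 3-benzyloxy group (Felkin–Anh sense), setting C4 as R with the 4-hydroxyl cis to O3, the outcome expected for 2,3-cis-dihydroflavonols.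

Step 9
Reactants: 17 (2R,3R,4R)-3,7,8-tris(benzyloxy)-2-[4-(benzyloxy)phenyl]-3,4-dihydro-2H-chromen-4-ol
Product: 18 (2R,3R,4R)-3,7,8-tris(benzyloxy)-2-[4-(benzyloxy)phenyl]-6-bromo-3,4-dihydro-2H-chromen-4-ol
Conditions: NBS (1.0 equiv), MeCN, −10 to 0 °C, dark
Reagents that add atoms: N-bromosuccinimide, O=C1CCC(=O)N1Br
Why: Electrophilic aromatic bromination should take place at C6, para to the ring oxygen O1 and ortho to the 7-benzyloxy group, which is the most nucleophilic position of ring A and more electron-rich than any position of the mono-oxygenated 2-aryl ring.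

Step 10
Reactants: 18 (2R,3R,4R)-3,7,8-tris(benzyloxy)-2-[4-(benzyloxy)phenyl]-6-bromo-3,4-dihydro-2H-chromen-4-ol (one portion)
Product: 19 (2R,3R,4S)-3,7,8-tris(benzyloxy)-2-[4-(benzyloxy)phenyl]-6-bromo-3,4-dihydro-2H-chromen-4-ol
Conditions: camphorsulfonic acid (cat.), THF–H2O (4:1), rt
Reagents that add atoms: water, O
Why: Acid-catalysed SN1 exchange of the benzylic hydroxyl, in which the C4 cation (stabilised by the para 7-oxygen and the ortho ring oxygen) should take up water anti to the pseudo-axial 3-benzyloxy group, so that the 3,4-cis alcohol drains into the 3,4-trans (4S) epimer as in the known C4 epimerisation of 2,3-cis flavan-3,4-diols, while the 6-bromine blocks self-condensation at C6.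

Step 11
Reactants: 19 (2R,3R,4S)-3,7,8-tris(benzyloxy)-2-[4-(benzyloxy)phenyl]-6-bromo-3,4-dihydro-2H-chromen-4-ol
Product: 20 (2R,3R,4S)-3,7,8-tris(benzyloxy)-2-[4-(benzyloxy)phenyl]-6-(4,4,5,5-tetramethyl-1,3,2-dioxaborolan-2-yl)-3,4-dihydro-2H-chromen-4-ol
Conditions: B2pin2, Pd(dppf)Cl2 (cat.), KOAc, 1,4-dioxane, 85 °C
Reagents that add atoms: bis(pinacolato)diboron, CC1(C)OB(OC1(C)C)B1OC(C)(C)C(C)(C)O1
Why: Miyaura borylation of the aryl bromide under weakly basic conditions tolerates the free benzylic alcohol and the benzyl ethers and touches no stereocenter.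

Step 12
Reactants: 18 (2R,3R,4R)-3,7,8-tris(benzyloxy)-2-[4-(benzyloxy)phenyl]-6-bromo-3,4-dihydro-2H-chromen-4-ol; 20 (2R,3R,4S)-3,7,8-tris(benzyloxy)-2-[4-(benzyloxy)phenyl]-6-(4,4,5,5-tetramethyl-1,3,2-dioxaborolan-2-yl)-3,4-dihydro-2H-chromen-4-ol
Product: 21 (2R,2'R,3R,3'R,4R,4'S)-3,3',7,7',8,8'-hexakis(benzyloxy)-2,2'-bis[4-(benzyloxy)phenyl]-3,3',4,4'-tetrahydro-2H,2'H-[6,6'-bichromene]-4,4'-diol
Conditions: Pd(OAc)2 (cat.), SPhos, K3PO4, toluene–H2O, 80 °C
Reagents that add atoms: none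
Why: Suzuki–Miyaura coupling forms the C6–C6' bond between two rings that each carry a single ortho substituent, a case for which a bulky biaryl phosphine is adequate, and it leaves all six stereocenters untouched.

Step 13
Reactants: 21 (2R,2'R,3R,3'R,4R,4'S)-3,3',7,7',8,8'-hexakis(benzyloxy)-2,2'-bis[4-(benzyloxy)phenyl]-3,3',4,4'-tetrahydro-2H,2'H-[6,6'-bichromene]-4,4'-diol
Product: 22 (2R,2'R,3R,3'R,4R,4'S)-2,2'-bis(4-hydroxyphenyl)-3,3',4,4'-tetrahydro-2H,2'H-[6,6'-bichromene]-3,3',4,4',7,7',8,8'-octol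
Conditions: H2 (1 atm), Pd(OH)2/C, EtOAc–MeOH, rt
Reagents that add atoms: none
Why: Catalytic hydrogenolysis of the eight benzyl ethers under neutral conditions, in which aryl and alkyl benzyl ethers should cleave faster than the secondary benzylic C4–O bonds as long as the medium stays free of acid.

**Compound list**

1 | (S)-4-benzyl-1,3-oxazolidin-2-one | O=C1N[C@@H](Cc2ccccc2)CO1 | starting material
2 | (benzyloxy)acetyl chloride | O=C(Cl)COCc1ccccc1 | starting material
3 | (4S)-4-benzyl-3-[(benzyloxy)acetyl]-1,3-oxazolidin-2-one | O=C1OC[C@H](Cc2ccccc2)N1C(=O)COCc1ccccc1 | intermediate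
4 | 4-(benzyloxy)benzaldehyde | O=Cc1ccc(OCc2ccccc2)cc1 | starting material
5 | (4S)-4-benzyl-3-[(Z)-2-(benzyloxy)-1-[(dibutylboranyl)oxy]ethenyl]-1,3-oxazolidin-2-one (boron enolate, not isolated) | CCCCB(CCCC)O/C(=C\OCc1ccccc1)N1C(=O)OC[C@@H]1Cc1ccccc1 | intermediate
6 | (4S)-4-benzyl-3-[(2S,3R)-2-(benzyloxy)-3-[4-(benzyloxy)phenyl]-3-hydroxypropanoyl]-1,3-oxazolidin-2-one | O=C1OC[C@H](Cc2ccccc2)N1C(=O)[C@@H](OCc1ccccc1)[C@H](O)c1ccc(OCc2ccccc2)cc1 | intermediate
7 | (2S,3R)-2-(benzyloxy)-3-[4-(benzyloxy)phenyl]-3-hydroxypropaneperoxoic acid (not isolated) | OOC(=O)[C@@H](OCc1ccccc1)[C@H](O)c1ccc(OCc2ccccc2)cc1 | intermediate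
8 | (2S,3R)-2-(benzyloxy)-3-[4-(benzyloxy)phenyl]-3-hydroxypropanoic acid | OC(=O)[C@@H](OCc1ccccc1)[C@H](O)c1ccc(OCc2ccccc2)cc1 | intermediate
9 | (5S,6R)-5-(benzyloxy)-6-[4-(benzyloxy)phenyl]-2,2-dimethyl-1,3-dioxan-4-one | CC1(C)OC(=O)[C@@H](OCc2ccccc2)[C@@H](c2ccc(OCc3ccccc3)cc2)O1 | intermediate
10 | 3-fluorobenzene-1,2-diol | Oc1cccc(F)c1O | starting material
11 | 1,2-bis(benzyloxy)-3-fluorobenzene | Fc1cccc(OCc2ccccc2)c1OCc1ccccc1 | intermediate
12 | 1,2-bis(benzyloxy)-4-bromo-3-fluorobenzene | Fc1c(Br)ccc(OCc2ccccc2)c1OCc1ccccc1 | intermediate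
13 | [3,4-bis(benzyloxy)-2-fluorophenyl]lithium (not isolated) | [Li]c1ccc(OCc2ccccc2)c(OCc2ccccc2)c1F | intermediate
14 | lithium (5S,6R)-5-(benzyloxy)-4-[3,4-bis(benzyloxy)-2-fluorophenyl]-6-[4-(benzyloxy)phenyl]-2,2-dimethyl-1,3-dioxan-4-olate, either configuration at C4 (not isolated) | CC1(C)OC([O-])(c2ccc(OCc3ccccc3)c(OCc3ccccc3)c2F)[C@@H](OCc2ccccc2)[C@@H](c2ccc(OCc3ccccc3)cc2)O1.[Li+] | intermediate
15 | lithium (1R,2S)-2-(benzyloxy)-1-[4-(benzyloxy)phenyl]-3-[3,4-bis(benzyloxy)-2-fluorophenyl]-3-oxopropan-1-olate (not isolated) | O=C(c1ccc(OCc2ccccc2)c(OCc2ccccc2)c1F)[C@@H](OCc1ccccc1)[C@H]([O-])c1ccc(OCc2ccccc2)cc1.[Li+] | intermediate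
16 | (2R,3S)-3,7,8-tris(benzyloxy)-2-[4-(benzyloxy)phenyl]-2,3-dihydro-4H-chromen-4-one (2,3-cis) | O=C1c2ccc(OCc3ccccc3)c(OCc3ccccc3)c2O[C@H](c2ccc(OCc3ccccc3)cc2)[C@@H]1OCc1ccccc1 | intermediate
17 | (2R,3R,4R)-3,7,8-tris(benzyloxy)-2-[4-(benzyloxy)phenyl]-3,4-dihydro-2H-chromen-4-ol (all-cis) | O[C@@H]1c2ccc(OCc3ccccc3)c(OCc3ccccc3)c2O[C@H](c2ccc(OCc3ccccc3)cc2)[C@@H]1OCc1ccccc1 | intermediate
18 | (2R,3R,4R)-3,7,8-tris(benzyloxy)-2-[4-(benzyloxy)phenyl]-6-bromo-3,4-dihydro-2H-chromen-4-ol | O[C@@H]1c2cc(Br)c(OCc3ccccc3)c(OCc3ccccc3)c2O[C@H](c2ccc(OCc3ccccc3)cc2)[C@@H]1OCc1ccccc1 | intermediate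
19 | (2R,3R,4S)-3,7,8-tris(benzyloxy)-2-[4-(benzyloxy)phenyl]-6-bromo-3,4-dihydro-2H-chromen-4-ol (2,3-cis-3,4-trans) | O[C@H]1c2cc(Br)c(OCc3ccccc3)c(OCc3ccccc3)c2O[C@H](c2ccc(OCc3ccccc3)cc2)[C@@H]1OCc1ccccc1 | intermediate
20 | (2R,3R,4S)-3,7,8-tris(benzyloxy)-2-[4-(benzyloxy)phenyl]-6-(4,4,5,5-tetramethyl-1,3,2-dioxaborolan-2-yl)-3,4-dihydro-2H-chromen-4-ol | O[C@H]1c2cc(B3OC(C)(C)C(C)(C)O3)c(OCc3ccccc3)c(OCc3ccccc3)c2O[C@H](c2ccc(OCc3ccccc3)cc2)[C@@H]1OCc1ccccc1 | intermediate
21 | (2R,2'R,3R,3'R,4R,4'S)-3,3',7,7',8,8'-hexakis(benzyloxy)-2,2'-bis[4-(benzyloxy)phenyl]-3,3',4,4'-tetrahydro-2H,2'H-[6,6'-bichromene]-4,4'-diol | O[C@@H]1c2cc(-c3cc4c(c(OCc5ccccc5)c3OCc3ccccc3)O[C@H](c3ccc(OCc5ccccc5)cc3)[C@H](OCc3ccccc3)[C@H]4O)c(OCc3ccccc3)c(OCc3ccccc3)c2O[C@H](c2ccc(OCc3ccccc3)cc2)[C@@H]1OCc1ccccc1 | intermediate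
22 | (2R,2'R,3R,3'R,4R,4'S)-2,2'-bis(4-hydroxyphenyl)-3,3',4,4'-tetrahydro-2H,2'H-[6,6'-bichromene]-3,3',4,4',7,7',8,8'-octol | Oc1ccc([C@H]2Oc3c(cc(-c4cc5c(c(O)c4O)O[C@H](c4ccc(O)cc4)[C@H](O)[C@H]5O)c(O)c3O)[C@@H](O)[C@H]2O)cc1 | target

**Step count and risks**

Total step count: 13. Longest linear sequence: 11 steps (steps 1–4 and 7–13).

Steps most likely to fail:

1. Step 7. The aryllithium may add a second time if the cyclic hemiketal opens while aryllithium is still present, and the lithium keto-alkoxide may undergo retro-aldol cleavage or epimerise at C3 before the ring closes. The fallback separates the two bond formations. Setting out from aldol adduct 6, transamidation (AlMe3, MeNH(OMe)·HCl, CH2Cl2, 0 °C) should give the Weinreb amide (2S,3R)-2-(benzyloxy)-3-[4-(benzyloxy)phenyl]-3-hydroxy-N-methoxy-N-methylpropanamide F1. Its hydroxyl is deprotonated with i-PrMgCl and aryllithium 13 (from 12) is added at −78 °C; the chelated tetrahedral adduct survives until the aqueous quench and gives the isolated hydroxy ketone (2S,3R)-2-(benzyloxy)-3-[4-(benzyloxy)phenyl]-1-[3,4-bis(benzyloxy)-2-fluorophenyl]-3-hydroxypropan-1-one F2. K2CO3 in DMF at room temperature then closes ring C by intramolecular SNAr, and the route is rejoined at chromanone 16.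

2. Step 13. Over-reduction, that is hydrogenolysis of one or both benzylic C4–O bonds, may compete with the slower cleavage of the hindered alkyl benzyl ethers at O3 and O3'. The fallback masks the carbinols first. Setting out from 21, both C4 hydroxyls are silylated (TBSOTf, 2,6-lutidine, CH2Cl2, −78 °C) to the 4,4'-bis-O-(tert-butyldimethylsilyl) ether of 21, F3. Hydrogenolysis (H2, Pd(OH)2/C, EtOAc) then removes the eight benzyl groups while the benzylic silyl ethers resist C–O cleavage, giving the 4,4'-bis-O-(tert-butyldimethylsilyl) ether of the target, F4. Buffered fluoride (TBAF, AcOH, THF, 0 °C) removes the silyl groups and arrives at 22.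

3. Step 10. The C4 cation may be captured with poor facial selectivity, or be lost to elimination (flav-3-ene) or to intermolecular Friedel–Crafts alkylation. The fallback replaces the ionisation by a displacement. Setting out from 18, Mitsunobu inversion (4-nitrobenzoic acid, PPh3, DIAD, THF, 0 °C) should give the (2R,3S,4S) 4-nitrobenzoate of the 3,4-trans alcohol, F5. Methanolysis (K2CO3, MeOH, 0 °C) then returns to the route at 19.

Further compounds
F1 | step 7 | (2S,3R)-2-(benzyloxy)-3-[4-(benzyloxy)phenyl]-3-hydroxy-N-methoxy-N-methylpropanamide | CON(C)C(=O)[C@@H](OCc1ccccc1)[C@H](O)c1ccc(OCc2ccccc2)cc1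
F2 | step 7 | (2S,3R)-2-(benzyloxy)-3-[4-(benzyloxy)phenyl]-1-[3,4-bis(benzyloxy)-2-fluorophenyl]-3-hydroxypropan-1-one | O=C(c1ccc(OCc2ccccc2)c(OCc2ccccc2)c1F)[C@@H](OCc1ccccc1)[C@H](O)c1ccc(OCc2ccccc2)cc1
F3 | step 13 | 4,4'-bis-O-(tert-butyldimethylsilyl) ether of 21 | CC(C)(C)[Si](C)(C)O[C@@H]1c2cc(-c3cc4c(c(OCc5ccccc5)c3OCc3ccccc3)O[C@H](c3ccc(OCc5ccccc5)cc3)[C@H](OCc3ccccc3)[C@H]4O[Si](C)(C)C(C)(C)C)c(OCc3ccccc3)c(OCc3ccccc3)c2O[C@H](c2ccc(OCc3ccccc3)cc2)[C@@H]1OCc1ccccc1
F4 | step 13 | 4,4'-bis-O-(tert-butyldimethylsilyl) ether of 22 | Oc1ccc([C@H]2Oc3c(cc(-c4cc5c(c(O)c4O)O[C@H](c4ccc(O)cc4)[C@H](O)[C@H]5O[Si](C)(C)C(C)(C)C)c(O)c3O)[C@@H](O[Si](C)(C)C(C)(C)C)[C@H]2O)cc1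
F5 | step 10 | 4-nitrobenzoate ester of 19 (3,4-trans) | O=C(O[C@H]1c2cc(Br)c(OCc3ccccc3)c(OCc3ccccc3)c2O[C@H](c2ccc(OCc3ccccc3)cc2)[C@@H]1OCc1ccccc1)c1ccc([N+](=O)[O-])cc1
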